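**Retrosynthetic overview**
- The strategy rests on how the resorcinol ring (ring B) is fused to the seven-membered ring. One fusion carbon, C5a, is meta to both ring-B oxygens and bonded to C3 of the inner dihydrofuran. Its neighbour C9a is ortho and para to those oxygens and bonded to the CH that carries the 2,4-dihydroxyphenyl group. This is the pattern in which 3,5-dimethoxybenzyne takes up a carbon nucleophile and an acyl carbon.
- Both bonds from ring B are therefore cut together. This contracts the seven-membered ring to a 2-oxoindane-1-carboxylate on the central arene (ring A): C1 is the later furan C3, the ester carbon the later furan C2, and the ketone the later ArCH carbon.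
- Ring A carries two benzyl ethers and a bromine from the outset, the bromine at the carbon that will hold C3' of the outer furan. Once the dimethoxyaryl groups are in place, the ring-A oxygens could not be freed selectively and that carbon could not be attacked selectively.
- Order of rings: five-membered carbocycle (Rh carbenoid C–H insertion); seven-membered ring (aryne insertion); lactone (flattened to its enol carbonate for the Ir hydrogenation that sets the ArCH centre, then used to set C3); inner dihydrofuran (cation closure); outer dihydrofuran (Rh carbene insertion into a 4-methoxybenzyl ether); then BBr3.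

Key step: step 10

Assumption: the sense of induction written for Rh2(R-PTAD)4 follows the usual models for simpler substrates; if a test run shows the opposite sense, the mirror-image ligand is used and nothing else changes. For [Ir(cod)(tBu-PHOX)]BArF, a test run settles the choice of enantiomer.

Locants: tricyclic compounds carry dibenzo[a,d][7]annulene numbering (ring A = C1–C4, C5 = ester carbon, ring B = C6–C9, C10 = ketone or ArCH carbon, C11 = CH2). From the lactone onwards C5 is called C3 and the former ester carbon C2 (inner furan); C2' and C3' are the outer furan carbons.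

Step 1
Reactants: 1 methyl 2-(3,5-dihydroxyphenyl)acetate
Product: 2 methyl 2-[3,5-bis(benzyloxy)phenyl]acetate
Conditions: BnBr (2.3 equiv), K2CO3, DMF, 50 °C
Reagents that add atoms: benzyl bromide, BrCc1ccccc1
Why: Williamson etherification of both phenols; benzyl is chosen for ring A so that exactly these two oxygens can later be freed by BCl3 beside aryl methyl ethers and an aryl bromide.

Step 2
Reactants: 2 methyl 2-[3,5-bis(benzyloxy)phenyl]acetate
Product: 3 methyl 2-[3,5-bis(benzyloxy)-2-bromophenyl]acetate
Conditions: NBS (1.0 equiv), MeCN, 0 °C, dark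
Reagents that add atoms: N-bromosuccinimide, O=C1CCC(=O)N1Br
Why: Electrophilic aromatic bromination should go ortho to the side chain and para to a benzyloxy group (the site between the two ethers is more crowded), which places the handle for the outer furan before any more reactive arene is present and leaves a single ortho C–H for step 6.

Step 3
Reactants: 3 methyl 2-[3,5-bis(benzyloxy)-2-bromophenyl]acetate
Product: 4 2-[3,5-bis(benzyloxy)-2-bromophenyl]acetic acid
Conditions: LiOH, THF–H2O, rt; then 1 M HCl
Reagents that add atoms: lithium hydroxide, [Li+].[OH-]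
Why: Plain saponification of an unhindered methyl ester, to which ethers and the aryl bromide are inert.

Step 4
Reactants: 4 2-[3,5-bis(benzyloxy)-2-bromophenyl]acetic acid
Product: 6 methyl 4-[3,5-bis(benzyloxy)-2-bromophenyl]-3-oxobutanoate, via acyl imidazolide 5 (not isolated)
Conditions: CDI, THF, rt; then MeO2CCH2CO2K, MgCl2, Et3N, MeCN, rt to 40 °C; 1 M HCl work-up
Reagents that add atoms: 1,1'-carbonyldiimidazole, O=C(n1ccnc1)n1ccnc1; potassium methyl malonate, COC(=O)CC(=O)[O-].[K+]
Why: Masamune–Brooks chain extension, in which the acyl imidazolide C-acylates the magnesium enolate of the malonate half ester and decarboxylation gives the β-keto ester in one operation without self-condensation.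

Step 5
Reactants: 6 methyl 4-[3,5-bis(benzyloxy)-2-bromophenyl]-3-oxobutanoate
Product: 7 methyl 4-[3,5-bis(benzyloxy)-2-bromophenyl]-2-diazo-3-oxobutanoate
Conditions: 4-acetamidobenzenesulfonyl azide, Et3N, MeCN, 0 °C to rt
Reagents that add atoms: 4-acetamidobenzenesulfonyl azide, CC(=O)Nc1ccc(cc1)S(=O)(=O)N=[N+]=[N-]
Why: Regitz diazo transfer to the doubly activated methylene, which is far more acidic than the benzylic CH2.

Step 6
Reactants: 7 methyl 4-[3,5-bis(benzyloxy)-2-bromophenyl]-2-diazo-3-oxobutanoate
Product: 8 methyl 5,7-bis(benzyloxy)-4-bromo-2-oxoindane-1-carboxylate (enol form)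
Conditions: Rh2(OAc)4 (1 mol %), CH2Cl2, rt, slow addition
Reagents that add atoms: none
Why: Intramolecular aromatic C–H insertion (electrophilic substitution by the dirhodium carbenoid) closes the five-membered ring at the only free ortho carbon, which is activated by one ortho and one para benzyloxy group.

Step 7
Reactants: 9 3,5-dimethoxyphenol
Product: 10 2-bromo-3,5-dimethoxyphenol
Conditions: NBS (1.0 equiv), CH2Cl2, −78 to 0 °C
Reagents that add atoms: N-bromosuccinimide, O=C1CCC(=O)N1Br
Why: Low-temperature electrophilic bromination of the phenol should favour the less crowded carbon between OH and OMe over the carbon between the two methoxy groups, and a minor regioisomer is removable by chromatography.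

Step 8
Reactants: 10 2-bromo-3,5-dimethoxyphenol
Product: 11 (2-bromo-3,5-dimethoxyphenoxy)trimethylsilane
Conditions: HN(SiMe3)2, THF, 65 °C; concentrate
Reagents that add atoms: hexamethyldisilazane, C[Si](C)(C)N[Si](C)(C)C
Why: O-silylation of a phenol by hexamethyldisilazane, driven by loss of ammonia and needing no aqueous work-up.

Step 9
Reactants: 11 (2-bromo-3,5-dimethoxyphenoxy)trimethylsilane
Product: 14 3,5-dimethoxy-2-(trimethylsilyl)phenyl triflate, via aryllithium 12 (not isolated), via lithium silylphenoxide 13 (not isolated)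
Conditions: n-BuLi, THF, −78 °C; then Tf2O, −78 to 0 °C
Reagents that add atoms: n-butyllithium, [Li]CCCC; triflic anhydride, O=S(=O)(OS(=O)(=O)C(F)(F)F)C(F)(F)F
Why: Bromine–lithium exchange triggers the retro-Brook O-to-C silyl shift and the lithium phenoxide so formed is triflated in the same flask, the standard entry to ortho-silylaryl triflates.

Step 10
Reactants: 8 methyl 5,7-bis(benzyloxy)-4-bromo-2-oxoindane-1-carboxylate; 14 3,5-dimethoxy-2-(trimethylsilyl)phenyl triflate (1.5 equiv)
Product: 17 methyl 2,4-bis(benzyloxy)-1-bromo-7,9-dimethoxy-10-oxo-10,11-dihydro-5H-dibenzo[a,d][7]annulene-5-carboxylate (racemic), via 3,5-dimethoxybenzyne 15 (not isolated), via caesium benzocyclobutenoxide 16 (not isolated)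
Conditions: CsF (2.5 equiv), MeCN, 80 °C
Reagents that add atoms: caesium fluoride, [Cs+].[F-] (counter-ion of 16 only)
Why: Fluoride strips the silyl group from 14 and loss of triflate gives aryne 15, to which the caesium enolate of 8 adds through C1 at the aryne carbon remote from the flanking methoxy group, so that the aryl anion is left ortho to that methoxy group where the C–O dipole stabilises it. This anion closes on the C2 ketone (4-exo-trig) to give benzocyclobutenoxide 16, whose strained C1–C2 bond, shared by the four- and five-membered rings, breaks to an ester-stabilised, doubly benzylic carbanion that is protonated. The seven-membered ring is thus made by two-carbon expansion of the five-membered ring and not by end-to-end cyclisation, and both bonds from ring B (C5–C5a and C9a–C10) form in one operation. The closest known reaction type is the aryne acyl-alkylation of cyclic β-keto esters, which is established for 2-oxoindane-1-carboxylates. The one new stereocentre, C5, arises racemic by unselective protonation and needs no control, because it is made planar in step 14 and set in step 16. The selectivity needed is the orientation of addition to the unsymmetrical aryne, which the methoxy group next to the triple bond secures; C- over O-arylation is favoured by the soft, fully enolised keto ester, and the aryl bromide and benzyl ethers are inert to CsF.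

Step 11
Reactants: 17 keto ester
Product: 18 methyl 2,4-bis(benzyloxy)-1-bromo-7,9-dimethoxy-10-(trifluoromethylsulfonyloxy)-5H-dibenzo[a,d][7]annulene-5-carboxylate (racemic)
Conditions: KN(SiMe3)2 (1.1 equiv), THF, −78 °C; PhNTf2, −78 to 0 °C
Reagents that add atoms: N-phenylbis(trifluoromethanesulfonimide), O=S(=O)(N(c1ccccc1)S(=O)(=O)C(F)(F)F)C(F)(F)F
Why: Enol triflate formation: the C11 protons of the deoxybenzoin-type ketone are several pKa units more acidic than the diarylacetate C5–H, so one equivalent of base gives the ketone enolate; this avoids adding a basic aryl-metal reagent to a readily enolised ketone.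

Step 12
Reactants: 18 enol triflate; 19 2,4-dimethoxyphenylboronic acid
Product: 20 methyl 2,4-bis(benzyloxy)-1-bromo-10-(2,4-dimethoxyphenyl)-7,9-dimethoxy-5H-dibenzo[a,d][7]annulene-5-carboxylate (racemic)
Conditions: Pd(PPh3)4 (5 mol %), aq. Na2CO3, DME, 50–60 °C
Reagents that add atoms: none
Why: Suzuki–Miyaura coupling in which zerovalent palladium should insert into the conjugated vinyl C–OTf bond well before the electron-rich, doubly ortho-substituted C–Br bond, giving the C10=C11 alkene directly and with fixed position.

Step 13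
Reactants: 20 alkene ester
Product: 22 racemic tetracyclic lactone (C4–O closed onto the C5 ester carbonyl as a 3-arylbenzofuran-2(3H)-one; C2–OH free, C1–Br, C10=C11 alkene), via dihydroxy ester 21 (not isolated)
Conditions: BCl3 (4 equiv), C6HMe5 (6 equiv), CH2Cl2, −78 °C; aq. work-up; then TsOH·H2O (10 mol %), PhMe, 80 °C
Reagents that add atoms: none
Why: BCl3 with pentamethylbenzene as benzyl-cation scavenger cleaves aryl benzyl ethers at −78 °C without touching aryl methyl ethers, the alkene or C–Br, and acid-catalysed transesterification then closes the C4 phenol onto the ester (five-membered lactone), which tells the two ring-A oxygens apart.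

Step 14
Reactants: 22 racemic lactone
Product: 23 achiral bis(methyl carbonate): 2-(methoxycarbonyloxy)benzofuran (C2=C3 now part of an aromatic furan) with the ring-A C2 oxygen also as methyl carbonate
Conditions: ClCO2Me (3 equiv), Et3N (3.5 equiv), THF, 0 °C, argon
Reagents that add atoms: methyl chloroformate, COC(=O)Cl
Why: O-acylation of a 3-arylbenzofuranone enolate to its bench-stable enol carbonate (C-acylation would need a crowded quaternary centre) turns the labile stereocentre into an sp2 carbon, so that the hydrogenation substrate has no stereocentre that could override the catalyst.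

Step 15
Reactants: 23 achiral bis(methyl carbonate)
Product: 24 (10S)-10,11-dihydro bis(methyl carbonate)
Conditions: [Ir(cod)(tBu-PHOX)]BArF (2–5 mol %, ligand handedness selected for (10S)-24), H2 (50–100 bar), CH2Cl2, rt
Reagents that add atoms: none
Why: Iridium–N,P-catalysed asymmetric hydrogenation of an unfunctionalised trisubstituted aryl alkene, in which the ligand alone chooses the face of C10=C11 and sets C10 as S, while the tetrasubstituted aromatic furan bond, the carbonates and C–Br are not reduced.

Step 16
Reactants: 24 (10S)-bis(methyl carbonate)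
Product: 26 (3S,10S)-lactone (C2–OH of ring A free, C1–Br), via dihydroxy ester 25 (not isolated)
Conditions: K2CO3 (cat.), MeOH–THF, 0 °C, argon; AcOH; then TsOH·H2O (cat.), PhMe, 80 °C; then DBU (10 mol %), rt
Reagents that add atoms: methanol, CO (in 25 only)
Why: Base-catalysed transesterification removes both carbonates, acid re-closes ring-opened hydroxy ester, and the very acidic C3–H of the 3-arylbenzofuranone lets DBU equilibrate C3 to the 3S isomer, in which the C10 aryl group stands pseudo-axial on the rigid tetracycle and clear of the C9 methoxy group (relief of A(1,3) strain), so C3 is set under thermodynamic control by C10.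

Step 17
Reactants: 26 (3S,10S)-lactone
Product: 27 (3S,10S)-lactol (anomers at C2)
Conditions: i-Bu2AlH (3 equiv), CH2Cl2, −78 °C; aq. potassium sodium tartrate
Reagents that add atoms: none
Why: Partial lactone reduction stops at the aluminium hemiacetal at low temperature, one equivalent being spent on the phenol, and the non-acidic work-up avoids dehydration to the benzofuran and leaves C3 untouched.

Step 18
Reactants: 27 (3S,10S)-lactol; 28 4-methoxyphenylmagnesium bromide (5 equiv)
Product: 29 (5S,10S)-1-bromo-10-(2,4-dimethoxyphenyl)-5-[hydroxy(4-methoxyphenyl)methyl]-7,9-dimethoxy-10,11-dihydro-5H-dibenzo[a,d][7]annulene-2,4-diol (carbinol epimers)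
Conditions: THF, 0 °C; aq. NH4Cl
Reagents that add atoms: none
Why: Grignard addition to the hydroxy-aldehyde tautomer released from the lactol as its magnesium phenoxide should outrun enolisation of the diarylacetaldehyde, and the carbinol configuration is irrelevant because that carbon is ionised in step 19.

Step 19
Reactants: 29 triol
Product: 30 (2S,3S,10S)-bromophenol with the inner trans-2-(4-methoxyphenyl)-2,3-dihydrofuran closed
Conditions: TsOH·H2O (10 mol %), CH2Cl2, 0 °C to rt
Reagents that add atoms: none
Why: Acid ionises the 4-methoxybenzylic alcohol to a quinone-methide-like cation that only the C4 phenol can reach (5-exo closure), and the reversible closure places the C2 aryl group anti to ring B at C3, which sets C2 as S (2,3-trans) under thermodynamic control.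

Step 20
Reactants: 30 bromophenol; 31 4-methoxybenzyl chloride
Product: 32 (2S,3S,10S)-4-methoxybenzyl ether
Conditions: K2CO3, n-Bu4NI (cat.), DMF, rt
Reagents that add atoms: none
Why: Williamson etherification of the only free phenol; the 4-methoxybenzyl group is not a protecting group, since its CH2 and aryl ring become C2' and its aryl substituent.

Step 21
Reactants: 32 4-methoxybenzyl ether; 33 3,5-dimethoxybenzonitrile
Product: 36 N–H ketimine (ring-A C1–C(=NH)–(3,5-dimethoxyphenyl)), via aryllithium 34 (not isolated), via lithium ketimide 35 (not isolated)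
Conditions: n-BuLi, THF, −78 °C; 33, −78 to 0 °C; MeOH
Reagents that add atoms: n-butyllithium, [Li]CCCC
Why: Bromine–lithium exchange at −78 °C outruns any benzylic deprotonation, the aryllithium adds once to the non-enolisable nitrile, and the crowded N–H ketimine survives a methanol quench.

Step 22
Reactants: 36 N–H ketimine
Product: 37 hydrazone
Conditions: N2H4·H2O (excess), AcOH (cat.), EtOH, 80 °C
Reagents that add atoms: hydrazine, NN
Why: Transimination, in which the protonated ketimine is more electrophilic than the corresponding doubly ortho-substituted benzophenone and the exchange is driven by loss of ammonia.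

Step 23
Reactants: 37 hydrazone
Product: 39 (2S,3S,10S,2'S,3'R)-octamethyl ether with a cis outer dihydrofuran, via diaryldiazomethane 38 (not isolated)
Conditions: MnO2, CH2Cl2, rt, filter; then Rh2(R-PTAD)4 (1 mol %), CH2Cl2, 0 °C
Reagents that add atoms: none
Why: Dehydrogenation of the hydrazone gives the diazo compound and the donor/donor dirhodium carbene inserts into the ether-activated benzylic C–H bond through a five-membered transition state, a reaction known to give cis-2,3-diaryl-2,3-dihydrobenzofurans; C3' (R) is set by the chiral carboxylate ligands, because the nearest core stereocentre is remote, and C2' follows as cis.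

Step 24
Reactants: 39 cis octamethyl ether
Product: 40 (2S,3S,10S,2'R,3'R)-octamethyl ether of the target
Conditions: CF3CO2H (2 equiv), CH2Cl2, 0 °C to rt
Reagents that add atoms: none
Why: Acid opens the C2'–O bond reversibly to the 4-methoxybenzyl cation and re-closure by the adjacent phenol, faster than proton loss from C3', gives the more stable 2',3'-trans isomer, while the inner furan is already trans and C3' is not involved.

Step 25
Reactants: 40 octamethyl ether
Product: 41 CNP0154047.3 (target)
Conditions: BBr3 (20 equiv), CH2Cl2, −78 °C to rt; then ice–water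
Reagents that add atoms: none
Why: Lewis-acid demethylation of all eight aryl methyl ethers by bromide attack on the boron-complexed OMe groups; any reversible opening of a furan C2–O bond should re-close to the trans isomers already present, and no C–H stereocentre is ionisable.

**Compound list**
1 | methyl 2-(3,5-dihydroxyphenyl)acetate | COC(=O)Cc1cc(O)cc(O)c1 | starting material
2 | methyl 2-[3,5-bis(benzyloxy)phenyl]acetate | COC(=O)Cc1cc(OCc2ccccc2)cc(OCc2ccccc2)c1 | intermediate
3 | methyl 2-[3,5-bis(benzyloxy)-2-bromophenyl]acetate | COC(=O)Cc1cc(OCc2ccccc2)cc(OCc2ccccc2)c1Br | intermediate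
4 | 2-[3,5-bis(benzyloxy)-2-bromophenyl]acetic acid | OC(=O)Cc1cc(OCc2ccccc2)cc(OCc2ccccc2)c1Br | intermediate
5 | acyl imidazolide of 4 | O=C(Cc1cc(OCc2ccccc2)cc(OCc2ccccc2)c1Br)n1ccnc1 | intermediate
6 | methyl 4-[3,5-bis(benzyloxy)-2-bromophenyl]-3-oxobutanoate | COC(=O)CC(=O)Cc1cc(OCc2ccccc2)cc(OCc2ccccc2)c1Br | intermediate
7 | methyl 4-[3,5-bis(benzyloxy)-2-bromophenyl]-2-diazo-3-oxobutanoate | COC(=O)C(=[N+]=[N-])C(=O)Cc1cc(OCc2ccccc2)cc(OCc2ccccc2)c1Br | intermediate
8 | methyl 5,7-bis(benzyloxy)-4-bromo-2-oxoindane-1-carboxylate (drawn as its enol) | COC(=O)C1=C(O)Cc2c(Br)c(OCc3ccccc3)cc(OCc3ccccc3)c21 | intermediate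
9 | 3,5-dimethoxyphenol | COc1cc(O)cc(OC)c1 | starting material
10 | 2-bromo-3,5-dimethoxyphenol | COc1cc(O)c(Br)c(OC)c1 | intermediate
11 | (2-bromo-3,5-dimethoxyphenoxy)trimethylsilane | COc1cc(O[Si](C)(C)C)c(Br)c(OC)c1 | intermediate
12 | (2-lithio-3,5-dimethoxyphenoxy)trimethylsilane | COc1cc(O[Si](C)(C)C)c([Li])c(OC)c1 | intermediate
13 | lithium 3,5-dimethoxy-2-(trimethylsilyl)phenoxide | COc1cc([O-])c([Si](C)(C)C)c(OC)c1.[Li+] | intermediate
14 | 3,5-dimethoxy-2-(trimethylsilyl)phenyl triflate | COc1cc(OC)c([Si](C)(C)C)c(OS(=O)(=O)C(F)(F)F)c1 | intermediate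
15 | 3,5-dimethoxybenzyne | COC1=CC(OC)=CC#C1 | intermediate
16 | caesium benzocyclobutenoxide (aryne adduct closed on the indanone ketone, racemic) | COC(=O)C12c3cc(OC)cc(OC)c3C1([O-])Cc1c(Br)c(OCc3ccccc3)cc(OCc3ccccc3)c12.[Cs+] | intermediate
17 | methyl 2,4-bis(benzyloxy)-1-bromo-7,9-dimethoxy-10-oxo-10,11-dihydro-5H-dibenzo[a,d][7]annulene-5-carboxylate (racemic) | COC(=O)C1c2cc(OC)cc(OC)c2C(=O)Cc2c(Br)c(OCc3ccccc3)cc(OCc3ccccc3)c21 | intermediate
18 | C10 enol triflate of 17 (racemic) | COC(=O)C1c2cc(OC)cc(OC)c2C(OS(=O)(=O)C(F)(F)F)=Cc2c(Br)c(OCc3ccccc3)cc(OCc3ccccc3)c21 | intermediate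
19 | 2,4-dimethoxyphenylboronic acid | COc1ccc(B(O)O)c(OC)c1 | starting material
20 | methyl 2,4-bis(benzyloxy)-1-bromo-10-(2,4-dimethoxyphenyl)-7,9-dimethoxy-5H-dibenzo[a,d][7]annulene-5-carboxylate (racemic) | COC(=O)C1c2cc(OC)cc(OC)c2C(c2ccc(OC)cc2OC)=Cc2c(Br)c(OCc3ccccc3)cc(OCc3ccccc3)c21 | intermediate
21 | 2,4-dihydroxy analogue of 20 (racemic) | COC(=O)C1c2cc(OC)cc(OC)c2C(c2ccc(OC)cc2OC)=Cc2c(Br)c(O)cc(O)c21 | intermediate
22 | racemic tetracyclic lactone with C10=C11 alkene | O=C1Oc2cc(O)c(Br)c3c2C1c1cc(OC)cc(OC)c1C(c1ccc(OC)cc1OC)=C3 | intermediate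
23 | achiral enol carbonate / aryl carbonate (2-(methoxycarbonyloxy)benzofuran) | COC(=O)Oc1oc2cc(OC(=O)OC)c(Br)c3c2c1-c1cc(OC)cc(OC)c1C(c1ccc(OC)cc1OC)=C3 | intermediate
24 | (10S)-10,11-dihydro derivative of 23 | COC(=O)Oc1oc2cc(OC(=O)OC)c(Br)c3c2c1-c1cc(OC)cc(OC)c1[C@H](c1ccc(OC)cc1OC)C3 | intermediate
25 | (10S)-dihydroxy methyl ester (C5 epimers) | COC(=O)C1c2cc(OC)cc(OC)c2[C@H](c2ccc(OC)cc2OC)Cc2c(Br)c(O)cc(O)c21 | intermediate
26 | (3S,10S)-lactone | O=C1Oc2cc(O)c(Br)c3c2[C@@H]1c1cc(OC)cc(OC)c1[C@H](c1ccc(OC)cc1OC)C3 | intermediate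
27 | (3S,10S)-lactol (anomers) | OC1Oc2cc(O)c(Br)c3c2[C@@H]1c1cc(OC)cc(OC)c1[C@H](c1ccc(OC)cc1OC)C3 | intermediate
28 | 4-methoxyphenylmagnesium bromide | COc1ccc([Mg]Br)cc1 | starting material
29 | (5S,10S)-triol (carbinol epimers) | Oc1cc(O)c(Br)c2c1[C@@H](C(O)c1ccc(OC)cc1)c1cc(OC)cc(OC)c1[C@H](c1ccc(OC)cc1OC)C2 | intermediate
30 | (2S,3S,10S)-bromophenol with inner trans-dihydrofuran | COc1ccc([C@H]2Oc3cc(O)c(Br)c4c3[C@@H]2c2cc(OC)cc(OC)c2[C@H](c2ccc(OC)cc2OC)C4)cc1 | intermediate
31 | 4-methoxybenzyl chloride | COc1ccc(CCl)cc1 | starting material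
32 | (2S,3S,10S)-4-methoxybenzyl ether of 30 | COc1ccc([C@H]2Oc3cc(OCc4ccc(OC)cc4)c(Br)c4c3[C@@H]2c2cc(OC)cc(OC)c2[C@H](c2ccc(OC)cc2OC)C4)cc1 | intermediate
33 | 3,5-dimethoxybenzonitrile | COc1cc(C#N)cc(OC)c1 | starting material
34 | aryllithium from 32 | COc1ccc([C@H]2Oc3cc(OCc4ccc(OC)cc4)c([Li])c4c3[C@@H]2c2cc(OC)cc(OC)c2[C@H](c2ccc(OC)cc2OC)C4)cc1 | intermediate
35 | lithium ketimide | COc1ccc([C@H]2Oc3cc(OCc4ccc(OC)cc4)c(C(=N[Li])c4cc(OC)cc(OC)c4)c4c3[C@@H]2c2cc(OC)cc(OC)c2[C@H](c2ccc(OC)cc2OC)C4)cc1 | intermediate
36 | N–H ketimine | COc1ccc([C@H]2Oc3cc(OCc4ccc(OC)cc4)c(C(=N)c4cc(OC)cc(OC)c4)c4c3[C@@H]2c2cc(OC)cc(OC)c2[C@H](c2ccc(OC)cc2OC)C4)cc1 | intermediate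
37 | hydrazone | COc1ccc([C@H]2Oc3cc(OCc4ccc(OC)cc4)c(C(=NN)c4cc(OC)cc(OC)c4)c4c3[C@@H]2c2cc(OC)cc(OC)c2[C@H](c2ccc(OC)cc2OC)C4)cc1 | intermediate
38 | diaryldiazomethane | COc1ccc([C@H]2Oc3cc(OCc4ccc(OC)cc4)c(C(=[N+]=[N-])c4cc(OC)cc(OC)c4)c4c3[C@@H]2c2cc(OC)cc(OC)c2[C@H](c2ccc(OC)cc2OC)C4)cc1 | intermediate
39 | (2S,3S,10S,2'S,3'R)-octamethyl ether, outer furan cis | COc1ccc([C@H]2Oc3cc4c(c5c3[C@@H]2c2cc(OC)cc(OC)c2[C@H](c2ccc(OC)cc2OC)C5)[C@@H](c2cc(OC)cc(OC)c2)[C@@H](c2ccc(OC)cc2)O4)cc1 | intermediate
40 | (2S,3S,10S,2'R,3'R)-octamethyl ether, both furans trans | COc1ccc([C@H]2Oc3cc4c(c5c3[C@@H]2c2cc(OC)cc(OC)c2[C@H](c2ccc(OC)cc2OC)C5)[C@@H](c2cc(OC)cc(OC)c2)[C@H](c2ccc(OC)cc2)O4)cc1 | intermediate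
41 | CNP0154047.3, (2S,3S,10S,2'R,3'R) | Oc1ccc([C@H]2Oc3cc4c(c5c3[C@@H]2c2cc(O)cc(O)c2[C@H](c2ccc(O)cc2O)C5)[C@@H](c2cc(O)cc(O)c2)[C@H](c2ccc(O)cc2)O4)cc1 | target

**Step count**
- Total step count: 25.
- Longest linear sequence: 22 (steps 1–6 and 10–25). Steps 7–9 form the three-step side branch to 14.

**Steps most likely to fail**

Step 15 (asymmetric hydrogenation).
- What may go wrong: hydrogen uptake may be slow or absent at an alkene flanked by a methoxy group, an ortho-methoxyaryl group and the C1 bromine, or the ligand may discriminate poorly between the two faces.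
- Fallback: it sets out from 22 and gives up catalytic induction for ionic hydrogenation plus resolution.
- Et3SiH and CF3CO2H in CH2Cl2 protonate C11, and the C10 cation, stabilised by two dimethoxyaryl rings, takes up hydride without any metal having to bind the alkene.
- Brief treatment with DBU then gives the racemic (3S*,10S*)-lactone F1.
- This racemate is resolved by preparative chromatography on a chiral stationary phase. Its (3S,10S) enantiomer is 26, where the route is rejoined, and steps 14 to 16 drop out.

Step 10 (aryne insertion).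
- What may go wrong: the aryl anion may be protonated before it closes on the ketone, which stops at plain α-arylation. The enol oxygen may be arylated, or addition may be sluggish at C1 next to the C7 benzyloxy group.
- Fallback: it sets out from 8 and makes the same two bonds one after the other.
- Pinhey arylation with 3,5-(MeO)2C6H3Pb(OAc)3 and pyridine in CHCl3 gives the quaternary 1-aryl keto ester F2. This is also what interrupted aryne addition would deliver.
- KOH in aqueous THF opens its non-enolisable β-keto ester by retro-Claisen cleavage of C1–C2 to the diarylacetate arylacetic acid F3.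
- Trifluoroacetic anhydride in CH2Cl2 then effects intramolecular Friedel–Crafts acylation at the ring-B carbon ortho and para to the methoxy groups, which returns to 17.

Step 23 (carbene C–H insertion).
- What may go wrong: azine formation, slow carbene generation from the crowded diazo compound, or loss of facial selectivity through a mismatch between catalyst and chiral core.
- Fallback: it sets out from 36 and replaces the insertion by a sulfur-ylide homologation.
- Aqueous oxalic acid hydrolyses the ketimine to the diaryl ketone F4.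
- Dimethylsulfonium methylide (Me3SI, NaH, DMSO–THF; Corey–Chaykovsky reaction) gives the 1,1-diaryl epoxide F5.
- ZnI2 in benzene induces Meinwald rearrangement to the diarylacetaldehyde F6.
- Grignard reagent 28 gives the carbinol F7.
- CF3CO2H with anisole in CH2Cl2 removes the 4-methoxybenzyl ether and closes the freed phenol on the benzylic cation to the trans dihydrofuran.
- C3' is then under substrate control only, so its epimer is removed by chromatography, and the route is rejoined at 40.

**Further compounds**
F1 | step 15 | racemic (3S*,10S*)-lactone (racemate of 26) | O=C1Oc2cc(O)c(Br)c3c2C1c1cc(OC)cc(OC)c1C(c1ccc(OC)cc1OC)C3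
F2 | step 10 | methyl 5,7-bis(benzyloxy)-4-bromo-1-(3,5-dimethoxyphenyl)-2-oxoindane-1-carboxylate (racemic) | COC(=O)C1(c2cc(OC)cc(OC)c2)C(=O)Cc2c(Br)c(OCc3ccccc3)cc(OCc3ccccc3)c21
F3 | step 10 | 2-[3,5-bis(benzyloxy)-2-bromo-6-[1-(3,5-dimethoxyphenyl)-2-methoxy-2-oxoethyl]phenyl]acetic acid (racemic) | COC(=O)C(c1cc(OC)cc(OC)c1)c1c(OCc2ccccc2)cc(OCc2ccccc2)c(Br)c1CC(=O)O
F4 | step 23 | diaryl ketone from 36 | COc1ccc([C@H]2Oc3cc(OCc4ccc(OC)cc4)c(C(=O)c4cc(OC)cc(OC)c4)c4c3[C@@H]2c2cc(OC)cc(OC)c2[C@H](c2ccc(OC)cc2OC)C4)cc1
F5 | step 23 | 1,1-diaryl epoxide (epimers at the new centre) | COc1ccc([C@H]2Oc3cc(OCc4ccc(OC)cc4)c(C5(CO5)c5cc(OC)cc(OC)c5)c4c3[C@@H]2c2cc(OC)cc(OC)c2[C@H](c2ccc(OC)cc2OC)C4)cc1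
F6 | step 23 | diarylacetaldehyde (epimers at C3') | COc1ccc([C@H]2Oc3cc(OCc4ccc(OC)cc4)c(C(C=O)c4cc(OC)cc(OC)c4)c4c3[C@@H]2c2cc(OC)cc(OC)c2[C@H](c2ccc(OC)cc2OC)C4)cc1
F7 | step 23 | 4-methoxyphenyl carbinol (epimers at C2' and C3') | COc1ccc([C@H]2Oc3cc(OCc4ccc(OC)cc4)c(C(C(O)c4ccc(OC)cc4)c4cc(OC)cc(OC)c4)c4c3[C@@H]2c2cc(OC)cc(OC)c2[C@H](c2ccc(OC)cc2OC)C4)cc1
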